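**Retrosynthetic overview**

- The target is 6-benzoyl-7-hydroxy-2,2-dimethyl-8,8-diprenyl-2H-chromen-5(8H)-one (chromene numbering O1, C2, C3, C4, C4a, C5 to C8, C8a; ring A is the carbocycle, ring B the pyran). The benzoyl carbonyl on C6 and the C5 oxygen form a 1,3-dicarbonyl pair that is carried as a 3-phenylisoxazole (ring oxygen = O5, ring C4 = C6). Of the two oxygens flanking C4a, only O8a is then free to close the pyran.
- Endgame: reductive N–O cleavage and hydrolysis of the resulting enaminone unveil the benzoyl triketone. Before that, ring B is closed by prenal condensation at C4a and oxa-6π cyclisation onto O8a.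
- Ring A: C4a–C8a and C7–C8 are cut together. This leads back to the 5-methyl carbanion of ethyl 5-methyl-3-phenylisoxazole-4-carboxylate and diprenylketene, whose terminal carbon already carries both prenyl groups (C8).
- Diprenylketene comes from diethyl malonate and prenyl bromide by way of diprenylacetyl chloride. Order of rings: isoxazole (purchased), then ring A, then ring B.

Key step: step 7

Remark: the target has no stereocentre and is one enol tautomer of a cyclic β-triketone; the tautomer drawn in the target SMILES is taken as the product of the last step.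

**Route**

Step 1
Reactants: 1 diethyl malonate; 2 1-bromo-3-methylbut-2-ene (prenyl bromide)
Product: 4 diethyl 2,2-bis(3-methylbut-2-enyl)malonate, via diethyl 2-(3-methylbut-2-enyl)malonate 3 (not isolated)
Conditions: NaH (2.3 equiv), 2 (2.3 equiv), THF, 0 °C → rt
Reagents that add atoms: none
Why: Two successive SN2 alkylations of the malonate enolate at the primary carbon of the allylic bromide (malonic ester alkylation) should install both prenyl groups on the same carbon.

Step 2
Reactants: 4 diethyl 2,2-bis(3-methylbut-2-enyl)malonate
Product: 5 ethyl 5-methyl-2-(3-methylbut-2-enyl)hex-4-enoate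
Conditions: LiCl, H2O, DMSO, 160 °C
Reagents that add atoms: none
Why: Krapcho dealkoxycarbonylation (chloride attack on one ethyl group, loss of CO2, protonation by water) removes one ester under neutral conditions, so the acid-sensitive trisubstituted alkenes are not exposed to a hot free malonic acid.

Step 3
Reactants: 5 ethyl 5-methyl-2-(3-methylbut-2-enyl)hex-4-enoate
Product: 7 5-methyl-2-(3-methylbut-2-enyl)hex-4-enoic acid, via potassium 5-methyl-2-(3-methylbut-2-enyl)hex-4-enoate 6 (not isolated)
Conditions: KOH, EtOH/H2O, reflux; then 1 M HCl, 0 °C, to pH 3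
Reagents that add atoms: potassium hydroxide, [K+].[OH-]
Why: Ordinary saponification by acyl–oxygen cleavage, with brief cold acidification so that the γ,δ-unsaturated acid does not lactonise onto its alkenes.

Step 4
Reactants: 7 5-methyl-2-(3-methylbut-2-enyl)hex-4-enoic acid
Product: 8 5-methyl-2-(3-methylbut-2-enyl)hex-4-enoyl chloride
Conditions: (COCl)2, DMF (cat.), CH2Cl2, 0 °C → rt, argon sweep; volatiles removed in vacuo
Reagents that add atoms: oxalyl chloride, ClC(=O)C(=O)Cl
Why: Vilsmeier-catalysed acid chloride formation runs cold with only gaseous by-products, and the argon sweep keeps contact of the prenyl groups with HCl short.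

Step 5
Reactants: 9 5-methyl-3-phenylisoxazole-4-carboxylic acid
Product: 10 ethyl 5-methyl-3-phenylisoxazole-4-carboxylate
Conditions: EtI, K2CO3, DMF, rt
Reagents that add atoms: iodoethane, CCI
Why: SN2 O-alkylation of the carboxylate does not depend on attack at the carboxyl carbon, which is flanked by the 3-phenyl and 5-methyl groups.

Step 6
Reactants: 8 5-methyl-2-(3-methylbut-2-enyl)hex-4-enoyl chloride
Product: 11 diprenylketene (5-methyl-2-(3-methylbut-2-enyl)hexa-1,4-dien-1-one), kept as a filtered ether solution
Conditions: Et3N (1.2 equiv), Et2O, 0 °C → rt; filtration under argon; filtrate used at once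
Reagents that add atoms: none
Why: Dehydrochlorination of an α-branched acyl chloride by triethylamine is the standard way to a disubstituted ketene, and removal of the ammonium salt by filtration ensures that no proton source enters step 7.

Step 7
Reactants: 10 ethyl 5-methyl-3-phenylisoxazole-4-carboxylate; 11 diprenylketene
Product: 15 3-phenyl-5,5-bis(3-methylbut-2-enyl)-1,2-benzoxazole-4,6(5H,7H)-dione, via lateral lithio ester 12 (not isolated), via open-chain lithium enolate 13 (not isolated), via lithium enolate of the diketone 14 (not isolated)
Conditions: 2,2,6,6-tetramethylpiperidine, n-BuLi (1.05 equiv), THF, 0 °C; 10, −78 °C; 11 (1.1 equiv, Et2O solution, slow addition), −78 °C → rt; AcOH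
Reagents that add atoms: none
Why: Proposed new method: the lithium amide removes a proton from the 5-methyl group, whose anion is delocalised through the ring C4=C5 bond into the ester, and this carbon (future C4a) should add to the central carbon of the ketene (future C8a), as organolithium reagents and ester enolates do, to give the fully substituted lithium enolate 13 in a medium free of proton donors. On warming, 13 should acylate through C8 on the neighbouring ester carbon (C7) in a 6-(enolendo)-exo-trig Dieckmann closure that forms ring A and releases ethoxide. The closest known reactions are the lateral metalation and electrophile trapping of 5-methylisoxazole-4-carboxylates and the Michael–Dieckmann annulations of ortho-toluate anions; here the ketene stands in for the Michael acceptor and carries both prenyl groups on its terminal carbon, which spares a later double alkylation between two carbonyl groups. No stereocentre arises because C8 bears two identical prenyl groups. The selectivity needed is C- over O-acylation of 13: the six-membered enol lactone from O-acylation can be reopened by lithium ethoxide, whereas the diketone is withdrawn from the equilibrium as its C4a anion 14, stabilised by the C8a ketone and, through the isoxazole, by the C7 ketone. The hindered amine by-product should not consume the ketene, and slow addition of the ketene to the cold anion should hold back ketene dimerisation and self-condensation of the ester.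

Step 8
Reactants: 15 3-phenyl-5,5-bis(3-methylbut-2-enyl)-1,2-benzoxazole-4,6(5H,7H)-dione; 16 3-methylbut-2-enal (prenal)
Product: 18 isoxazole-fused chromenone (2,2-dimethyl-8,8-bis(3-methylbut-2-enyl)-2H-chromen-7(8H)-one carrying a 3-phenylisoxazole across C5–C6; ring oxygen on C5; ring C4 = C6), via Z-oxatriene 17 (not isolated)
Conditions: 16 (3 equiv), ethylenediammonium diacetate (20 mol %), toluene, 80 °C
Reagents that add atoms: none
Why: Amine-catalysed Knoevenagel condensation at C4a, the only enolisable position of this vinylogous 1,3-diketone, followed by oxa-6π electrocyclisation of the oxatriene onto the C8a carbonyl oxygen (the formal [3+3] annulation of enals with 1,3-dicarbonyl and phenol-type partners) should give the 2H-pyran, and no regioisomer can form because O5 is held in the isoxazole.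

Step 9
Reactants: 18 isoxazole-fused chromenone
Product: 19 6-[amino(phenyl)methylidene]-2,2-dimethyl-8,8-bis(3-methylbut-2-enyl)-2H-chromene-5,7(6H,8H)-dione (push–pull alkene, configurationally labile)
Conditions: Mo(CO)6 (1 equiv), H2O (10 equiv), MeCN, 80 °C
Reagents that add atoms: none
Why: Zerovalent molybdenum in wet acetonitrile cleaves the isoxazole N–O bond reductively to the β-aminoenone, with water as the hydrogen source, and leaves the alkenes, the enol ether and the ketones alone.

Step 10
Reactants: 19 6-[amino(phenyl)methylidene]-2,2-dimethyl-8,8-bis(3-methylbut-2-enyl)-2H-chromene-5,7(6H,8H)-dione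
Product: 21 6-benzoyl-7-hydroxy-2,2-dimethyl-8,8-bis(3-methylbut-2-enyl)-2H-chromen-5(8H)-one (target CNP0138894.0), via sodium enolate of the target 20 (not isolated)
Conditions: 2 M NaOH, EtOH, 60 °C; then 1 M HCl, 0 °C, to pH 3
Reagents that add atoms: sodium hydroxide, [Na+].[OH-]
Why: Hydroxide adds to the amino-bearing carbon of the push–pull alkene and ammonia is lost (addition–elimination hydrolysis of a vinylogous amide), the triketone leaving as its delocalised enolate, which should resist retro-Claisen cleavage until cold acidification frees the enol.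

**Compound list**

1 | diethyl malonate | CCOC(=O)CC(=O)OCC | starting material
2 | 1-bromo-3-methylbut-2-ene (prenyl bromide) | CC(C)=CCBr | starting material
3 | diethyl 2-(3-methylbut-2-enyl)malonate | CCOC(=O)C(CC=C(C)C)C(=O)OCC | intermediate (not isolated)
4 | diethyl 2,2-bis(3-methylbut-2-enyl)malonate | CCOC(=O)C(CC=C(C)C)(CC=C(C)C)C(=O)OCC | intermediate
5 | ethyl 5-methyl-2-(3-methylbut-2-enyl)hex-4-enoate | CCOC(=O)C(CC=C(C)C)CC=C(C)C | intermediate
6 | potassium 5-methyl-2-(3-methylbut-2-enyl)hex-4-enoate | [K+].[O-]C(=O)C(CC=C(C)C)CC=C(C)C | intermediate (not isolated)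
7 | 5-methyl-2-(3-methylbut-2-enyl)hex-4-enoic acid | OC(=O)C(CC=C(C)C)CC=C(C)C | intermediate
8 | 5-methyl-2-(3-methylbut-2-enyl)hex-4-enoyl chloride | ClC(=O)C(CC=C(C)C)CC=C(C)C | intermediate
9 | 5-methyl-3-phenylisoxazole-4-carboxylic acid | Cc1onc(-c2ccccc2)c1C(=O)O | starting material
10 | ethyl 5-methyl-3-phenylisoxazole-4-carboxylate | CCOC(=O)c1c(C)onc1-c1ccccc1 | intermediate
11 | diprenylketene, 5-methyl-2-(3-methylbut-2-enyl)hexa-1,4-dien-1-one | CC(C)=CCC(CC=C(C)C)=C=O | intermediate
12 | lithium salt of ethyl 5-methyl-3-phenylisoxazole-4-carboxylate deprotonated at the 5-methyl group | [Li+].[CH2-]c1onc(-c2ccccc2)c1C(=O)OCC | intermediate (not isolated)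
13 | lithium enolate of ethyl 5-[6-methyl-3-(3-methylbut-2-enyl)-2-oxohept-5-enyl]-3-phenylisoxazole-4-carboxylate (enolate toward the diprenyl carbon) | [Li+].[O-]C(Cc1onc(-c2ccccc2)c1C(=O)OCC)=C(CC=C(C)C)CC=C(C)C | intermediate (not isolated)
14 | lithium enolate of 15 (deprotonated at C7 of the benzoxazole, chromene C4a) | [Li+].[O-]C1=Cc2onc(-c3ccccc3)c2C(=O)C1(CC=C(C)C)CC=C(C)C | intermediate (not isolated)
15 | 3-phenyl-5,5-bis(3-methylbut-2-enyl)-1,2-benzoxazole-4,6(5H,7H)-dione | O=C1Cc2onc(-c3ccccc3)c2C(=O)C1(CC=C(C)C)CC=C(C)C | intermediate
16 | 3-methylbut-2-enal (prenal) | CC(C)=CC=O | starting material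
17 | (7Z)-7-(3-methylbut-2-enylidene)-3-phenyl-5,5-bis(3-methylbut-2-enyl)-1,2-benzoxazole-4,6(5H,7H)-dione | CC(C)=C\C=C1/C(=O)C(CC=C(C)C)(CC=C(C)C)C(=O)c2c(-c3ccccc3)noc12 | intermediate (not isolated)
18 | isoxazole-fused chromenone: 2,2-dimethyl-8,8-bis(3-methylbut-2-enyl)-2H-chromen-7(8H)-one with a 3-phenylisoxazole fused across C5–C6 (ring oxygen on C5, ring C4 = C6) | CC1(C)C=CC2=C(O1)C(CC=C(C)C)(CC=C(C)C)C(=O)c1c(-c3ccccc3)noc12 | intermediate
19 | 6-[amino(phenyl)methylidene]-2,2-dimethyl-8,8-bis(3-methylbut-2-enyl)-2H-chromene-5,7(6H,8H)-dione | CC1(C)C=CC2=C(O1)C(CC=C(C)C)(CC=C(C)C)C(=O)C(=C(N)c1ccccc1)C2=O | intermediate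
20 | sodium enolate of the target | [Na+].CC(C)=CCC1(CC=C(C)C)C([O-])=C(C(=O)c2ccccc2)C(=O)C2=C1OC(C)(C)C=C2 | intermediate (not isolated)
21 | 6-benzoyl-7-hydroxy-2,2-dimethyl-8,8-bis(3-methylbut-2-enyl)-2H-chromen-5(8H)-one | CC(C)=CCC1(CC=C(C)C)C(O)=C(C(=O)c2ccccc2)C(=O)C2=C1OC(C)(C)C=C2 | target

**Step count**

Total steps: 10. Longest linear sequence: 9 steps (steps 1 to 4 and 6 to 10, from diethyl malonate).

**Steps most likely to fail**

1. Step 7 (proposed new method). Several processes could divert it:
   - proton transfer from C4a to C8 within the adduct before ring closure, which would stall the sequence at the open-chain keto ester;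
   - O-acylation followed by isomerisation of the enol lactone to a stable pyranone;
   - dimerisation of the ketene, or incomplete ketene formation in step 6;
   - self-condensation of the lithiated ester.

   Fallback, using known chemistry, from 8 and 10 back to 15. Acid chloride 8 and N,O-dimethylhydroxylamine hydrochloride with pyridine in CH2Cl2 should give the Weinreb amide N-methoxy-N,5-dimethyl-2-(3-methylbut-2-enyl)hex-4-enamide F1. Addition of F1 to the lateral anion 12 (made from 10 with LiN(iPr)2 in THF at −78 °C) should give, after work-up, the keto ester ethyl 5-[6-methyl-3-(3-methylbut-2-enyl)-2-oxohept-5-enyl]-3-phenylisoxazole-4-carboxylate F2. Treating F2 with 2.2 equivalents of LiN(iPr)2 (THF, −78 → 0 °C) deprotonates first the doubly activated methylene and then the diprenyl methine, as in γ-functionalisation of β-keto ester dianions. Intramolecular Claisen (Dieckmann) acylation on the ester then closes ring A and gives 15 after acidic work-up. This sequence needs no ketene, so it also covers a failure of step 6.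

2. Step 8. The condensation may stop at the aldol stage, prenal may self-condense under amine catalysis faster than it is captured by the hindered enol, or a prenyl group on C8 may migrate by Cope rearrangement at the temperature required.

   Fallback from 15 back to 18. O-Alkylation of the C6 enol oxygen (chromene O8a) of 15 with 3-chloro-3-methylbut-1-yne (K2CO3, KI, acetone, reflux) should give the propargyl enol ether 6-(2-methylbut-3-yn-2-yloxy)-3-phenyl-5,5-bis(3-methylbut-2-enyl)-1,2-benzoxazol-4(5H)-one F3. Heating F3 in xylene at about 130 °C should trigger the propargyl Claisen rearrangement to the allenyl diketone 7-(3-methylbuta-1,2-dienyl)-3-phenyl-5,5-bis(3-methylbut-2-enyl)-1,2-benzoxazole-4,6(5H,7H)-dione F4 (racemic, transient). Tautomerisation and a [1,5]-hydrogen shift lead to oxatriene 17, which closes to 18; this is the classical propargyl ether route to 2,2-dimethylchromenes.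

3. Step 10. Hydrolysis of the hindered, doubly hydrogen-bonded vinylogous amide may be too slow at temperatures at which hydroxide starts to add to C8a and open the pyranone, or to cleave the C7–C8 bond in a retro-Claisen manner.

   Fallback from 19 back to 21. N-Acylation of 19 with Boc2O and catalytic DMAP in MeCN should give the carbamate tert-butyl N-[(2,2-dimethyl-5,7-dioxo-8,8-bis(3-methylbut-2-enyl)-7,8-dihydro-2H-chromen-6(5H)-ylidene)(phenyl)methyl]carbamate F5. Its nitrogen lone pair is drawn into the carbamate, so the amino-bearing carbon becomes far more electrophilic. Aqueous LiOH in THF at 0 °C should then displace tert-butyl carbamate by addition–elimination (the vinylogous counterpart of N-Boc activation for amide cleavage), and cold acidification gives 21.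

**Further compounds**

F1 | step 7 | N-methoxy-N,5-dimethyl-2-(3-methylbut-2-enyl)hex-4-enamide | CON(C)C(=O)C(CC=C(C)C)CC=C(C)C
F2 | step 7 | ethyl 5-[6-methyl-3-(3-methylbut-2-enyl)-2-oxohept-5-enyl]-3-phenylisoxazole-4-carboxylate | CCOC(=O)c1c(CC(=O)C(CC=C(C)C)CC=C(C)C)onc1-c1ccccc1
F3 | step 8 | 6-(2-methylbut-3-yn-2-yloxy)-3-phenyl-5,5-bis(3-methylbut-2-enyl)-1,2-benzoxazol-4(5H)-one | C#CC(C)(C)OC1=Cc2onc(-c3ccccc3)c2C(=O)C1(CC=C(C)C)CC=C(C)C
F4 | step 8 | 7-(3-methylbuta-1,2-dienyl)-3-phenyl-5,5-bis(3-methylbut-2-enyl)-1,2-benzoxazole-4,6(5H,7H)-dione (racemic) | CC(C)=C=CC1C(=O)C(CC=C(C)C)(CC=C(C)C)C(=O)c2c(-c3ccccc3)noc12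
F5 | step 10 | tert-butyl N-[(2,2-dimethyl-5,7-dioxo-8,8-bis(3-methylbut-2-enyl)-7,8-dihydro-2H-chromen-6(5H)-ylidene)(phenyl)methyl]carbamate | CC1(C)C=CC2=C(O1)C(CC=C(C)C)(CC=C(C)C)C(=O)C(=C(NC(=O)OC(C)(C)C)c1ccccc1)C2=O
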